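Ring B, the seven-membered ring (C1, C5–C10, daucane numbering), bears oxygen at C6 and C8. This 1,3-pattern next to quaternary C1 is the retron of a Brook-rearrangement-mediated [3+4] annulation. The lithium dienolate of an enantiopure 1-acetyl-2-methylcyclopentene (C7–C6–C5=C1 on ring A) adds to the carbonyl C8 of an acryloylsilane. Silicon migration to oxygen turns C8 into a carbanion that closes a cis-divinylcyclopropanolate on C6. Strain-releasing anionic oxy-Cope rearrangement then unites the like-polarised β-carbons C10 and C1. One operation forms C7–C8 and C10–C1, sets C1, and leaves C6 (ketone) and C8 (enol silane) differentiated.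

Key step: step 5

Remark on numbering: daucane numbering is used throughout. C1 is the quaternary ring-fusion carbon bearing methyl C15. C2 and C3 follow, C4 is the carbinol carbon of ring A, and C5 is the ring-fusion CH. C6 to C10 complete ring B, and C14 is the methyl on C8. β is the face of C15 and α is the face of H5.

Assumption: compounds 1, 5 and 21 and all unnumbered reagents are taken as commercial.

Step 1
Reactants: 1 2-bromo-3-methylcyclopent-2-en-1-one
Product: 2 (S)-2-bromo-3-methylcyclopent-2-en-1-ol
Conditions: (R)-2-methyl-CBS-oxazaborolidine (10 mol%), BH3·SMe2, THF, −20 °C; MeOH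
Reagents that add atoms: none
Why: Corey–Bakshi–Shibata reduction, in which the bromoalkenyl arm takes the large-group position of the catalyst–borane complex, so hydride delivery sets C4 as (S), a temporary stereocentre that later controls C1, C5 and C6.

Step 2
Reactants: 2 (S)-2-bromo-3-methylcyclopent-2-en-1-ol
Product: 4 (S)-1-(5-hydroxy-2-methylcyclopent-1-en-1-yl)ethan-1-one, via lithio alkoxide 3 (not isolated)
Conditions: t-BuLi (3.1 equiv), Et2O, −78 °C; MeC(O)N(OMe)Me, −78 → 0 °C; H2O
Reagents that add atoms: N-methoxy-N-methylacetamide CC(=O)N(C)OC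
Why: O–H deprotonation and bromine–lithium exchange give 3, whose acylation stops at the ketone stage (Weinreb ketone synthesis) and leaves C4 untouched.

Step 3
Reactants: 5 allyloxy(tert-butyl)dimethylsilane
Product: 6 rac-1-[tert-butyl(dimethyl)silyl]prop-2-en-1-ol
Conditions: s-BuLi (1.2 equiv), THF, −78 → −30 °C; H2O
Reagents that add atoms: none
Why: Retro-Brook (1,2-silyl-Wittig) rearrangement, in which lithiation α to oxygen is followed by migration of silicon from O to C, driven by alkoxide formation; the racemic stereocentre is erased in step 4.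

Step 4
Reactants: 6 rac-1-[tert-butyl(dimethyl)silyl]prop-2-en-1-ol
Product: 7 1-[tert-butyl(dimethyl)silyl]prop-2-en-1-one (acryloylsilane)
Conditions: (COCl)2, DMSO, CH2Cl2, −78 °C; Et3N, −78 → −20 °C
Reagents that add atoms: none
Why: Swern oxidation of an α-hydroxysilane is the standard entry to acylsilanes and avoids the acid or strong base that would trigger Brook rearrangement or polymerisation.

Step 5
Reactants: 4 (S)-1-(5-hydroxy-2-methylcyclopent-1-en-1-yl)ethan-1-one; 7 1-[tert-butyl(dimethyl)silyl]prop-2-en-1-one
Product: 12 trans-fused ketol (4β-OH; 5α-H; 1β-CH3; C6 ketone; C8=C9 TBS enol ether), via alkoxide-dienolate 8 (not isolated), via carbonyl adduct 9 (not isolated), via cis-divinylcyclopropanolate 10 (not isolated), via ring-expanded enolate 11 (not isolated)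
Conditions: LDA (2.2 equiv), THF, −78 °C; 7 (1.1 equiv), −78 → −30 °C; AcOH (4 equiv), −78 °C
Reagents that add atoms: none
Why: LDA gives 8 by kinetic α′-deprotonation, C7 adds 1,2 to the acylsilane carbonyl C8 (9), the 1,2-Brook shift of silicon from C8 to O8 reverses the polarity of C8, the siloxyallyl anion closes 3-exo-trig on the C6 ketone to give 10, and anionic oxy-Cope rearrangement breaks C6–C8 and forms C10–C1 to give 11. The closest known reaction type is exactly this Brook-rearrangement-mediated [3+4] annulation of acryloylsilanes with lithium enolates of alkenyl methyl ketones, 1-acetylcycloalkenes included. Ring B closes by the [3,3]-sigmatropic shift through the boat array that a cis-divinylcyclopropane enforces, driven by loss of cyclopropane strain and by enolate formation, so the quaternary carbon is made without intermolecular attack on the tetrasubstituted alkene. For C1, C9–H lies directly under the C5–C4 bond in that boat, so the C8–C9–C10 arm takes the ring A face that carries only H4, anti to the solvated C4 lithium alkoxide (which can also bridge to O6), C10 bonds to the α face of C1 and C15 ends β. C5 is set when 11 is protonated and stays epimerisable; the trans-fused ketol is the epimer that gains the O4–H···O6 hydrogen bond, and it alone is consumed in step 6. The step needs 1,2- over 1,4-addition to 7 (fast kinetic carbonyl addition of a lithium enolate at −78 °C, made irreversible by the Brook shift and ring closure) and [3+4] over [3+2] closure (the Cope shift of 10 is far faster than a vinylcyclopropane rearrangement).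

Step 6
Reactants: 12 trans-fused ketol
Product: 13 4β,6α-diol (5α-H; 1β-CH3; C8=C9 TBS enol ether)
Conditions: Me4NBH(OAc)3, MeCN/AcOH, −30 °C
Reagents that add atoms: none
Why: Evans–Saksena reduction, in which boron binds O4 and hands its hydride to C6 from the β face through a chair-like six-membered array to give the 4,6-anti diol with 6α-OH; this is open only to the trans-fused epimer, where O4 and C6 are cis on ring A, because the reagent does not reduce unbound ketones.

Step 7
Reactants: 13 4β,6α-diol
Product: 14 6α-TBS ether of 13 (4β-OH free)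
Conditions: TBSCl (1.05 equiv), imidazole, DMF, 0 °C
Reagents that add atoms: tert-butyldimethylsilyl chloride CC(C)(C)[Si](C)(C)Cl
Why: Sterically governed monosilylation, since the equatorial 6α-OH on the open α face reacts faster than 4β-OH, which is wedged between C6 and C15 on the β face.

Step 8
Reactants: 14 6α-TBS ether
Product: 15 C4 ketone (5α-H; 6α-OTBS; C8=C9 TBS enol ether)
Conditions: Dess–Martin periodinane, pyridine, CH2Cl2, 0 °C
Reagents that add atoms: none
Why: Dess–Martin oxidation under pyridine buffering is mild enough for the enol silane, the β-silyloxy ketone and the epimerisable C5.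

Step 9
Reactants: 15 C4 ketone
Product: 16 4β-hydroxy-4α-isopropyl compound (6α-OTBS; C8=C9 TBS enol ether)
Conditions: i-PrMgCl, CeCl3, THF, −78 °C
Reagents that add atoms: isopropylmagnesium chloride CC(C)[Mg]Cl
Why: Organocerium 1,2-addition, whose low basicity suppresses enolisation, β-elimination and hydride transfer; the β face of the C4 carbonyl is blocked by the vicinal C6 branch and by C15, so isopropyl enters from the α face and gives 4β-OH.

Step 10
Reactants: 16 4β-hydroxy-4α-isopropyl compound
Product: 18 C8 alkenyl triflate (C8=C9), via cesium enolate 17 (not isolated)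
Conditions: CsF, PhNTf2, DME, rt
Reagents that add atoms: N-phenylbis(trifluoromethanesulfonimide) O=S(=O)(N(c1ccccc1)S(=O)(=O)C(F)(F)F)C(F)(F)F
Why: Fluoride-triggered enolate O-sulfonylation, in which the enol silane is cleaved faster than the hindered alkyl silyl ether and the regiodefined enolate 17 is trapped in situ, so the C8=C9 position set in step 5 is kept.

Step 11
Reactants: 18 C8 alkenyl triflate
Product: 19 6-O-TBS-jaeschkeanadiol (6α-TBSO-dauc-8-en-4β-ol)
Conditions: MeMgBr (3 equiv), Fe(acac)3 (5 mol%), THF/NMP, −30 °C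
Reagents that add atoms: methylmagnesium bromide C[Mg]Br
Why: Iron-catalysed Kumada-type cross-coupling of an alkenyl triflate is fast at low temperature, keeps the alkene position and installs C14, with one equivalent of Grignard reagent spent on O4–H.

Step 12
Reactants: 19 6-O-TBS-jaeschkeanadiol
Product: 20 jaeschkeanadiol (dauc-8-ene-4β,6α-diol)
Conditions: TBAF, THF, 40 °C
Reagents that add atoms: none
Why: Fluoride desilylation frees 6α-OH, and no other group present is fluoride-labile.

Step 13
Reactants: 20 jaeschkeanadiol; 21 4-acetoxybenzoyl chloride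
Product: 23 ferutinin [6α-(4-hydroxybenzoyloxy)dauc-8-en-4β-ol], via ferutinin O-acetate 22 (not isolated)
Conditions: Et3N, DMAP (cat.), CH2Cl2, rt; pyrrolidine, rt
Reagents that add atoms: none
Why: DMAP-catalysed acylation occurs only at the secondary 6α-OH (tertiary 4β-OH is inert), and aminolysis by pyrrolidine then removes the far more electrophilic aryl acetate of 22 without touching the hindered aroate.

Step 14
Reactants: 23 ferutinin
Product: 24 ferutinin 8α,9α-epoxide
Conditions: mCPBA, CH2Cl2, −10 °C
Reagents that add atoms: 3-chloroperoxybenzoic acid O=C(OO)c1cccc(Cl)c1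
Why: Prilezhaev epoxidation of the only alkene, in which C15 shields the β face of ring B, so oxygen is delivered to the α face and fixes the C8–O configuration of the target.

Step 15
Reactants: 24 ferutinin 8α,9α-epoxide
Product: 27 target 6α-(4-hydroxybenzoyloxy)dauc-9-ene-4β,8α-diol (1R;4R;5S;6S;8R), via hydroxy selenide 25 (not isolated), via selenoxide 26 (not isolated)
Conditions: PhSeSePh, NaBH4, EtOH, 60 °C; H2O2, THF, 0 °C → rt
Reagents that add atoms: none
Why: Organoselenium epoxide-to-allylic-alcohol transposition, in which phenylselenolate opens 24 by SN2 attack at the less substituted C9 (25, C8–O bond untouched), and syn elimination of selenoxide 26 can engage only a C10 hydrogen because C8 is fully substituted, which places the alkene at C9=C10.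

Compound list
1 | 2-bromo-3-methylcyclopent-2-en-1-one | CC1=C(Br)C(=O)CC1 | starting material
2 | (S)-2-bromo-3-methylcyclopent-2-en-1-ol | CC1=C(Br)[C@@H](O)CC1 | intermediate
3 | lithium (S)-2-lithio-3-methylcyclopent-2-en-1-olate | [Li+].[Li]C1=C(C)CC[C@@H]1[O-] | intermediate
4 | (S)-1-(5-hydroxy-2-methylcyclopent-1-en-1-yl)ethan-1-one | CC(=O)C1=C(C)CC[C@@H]1O | intermediate
5 | allyloxy(tert-butyl)dimethylsilane | C=CCO[Si](C)(C)C(C)(C)C | starting material
6 | rac-1-[tert-butyl(dimethyl)silyl]prop-2-en-1-ol | C=CC(O)[Si](C)(C)C(C)(C)C | intermediate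
7 | 1-[tert-butyl(dimethyl)silyl]prop-2-en-1-one | C=CC(=O)[Si](C)(C)C(C)(C)C | intermediate
8 | dilithium alkoxide-dienolate of 4 | [Li+].[Li+].C=C([O-])C1=C(C)CC[C@@H]1[O-] | intermediate
9 | dilithium carbonyl adduct of 8 and 7 (C8 unassigned) | [Li+].[Li+].C=CC([O-])([Si](C)(C)C(C)(C)C)CC(=O)C1=C(C)CC[C@@H]1[O-] | intermediate
10 | dilithium cis-divinylcyclopropanolate (C6–C7–C8 ring; vinyl and cyclopentenyl cis) | [Li+].[Li+].C=C[C@@]1(O[Si](C)(C)C(C)(C)C)C[C@@]1([O-])C2=C(C)CC[C@@H]2[O-] | intermediate
11 | dilithium ring-expanded C5=C6 enolate (4β-alkoxide; 1β-CH3) | [Li+].[Li+].[O-][C@H]1CC[C@]2(C)CC=C(O[Si](C)(C)C(C)(C)C)CC([O-])=C21 | intermediate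
12 | trans-fused ketol (4β-OH; 5α-H; 1β-CH3; C6 ketone; C8=C9 TBS enol ether) | O[C@H]1CC[C@]2(C)CC=C(O[Si](C)(C)C(C)(C)C)CC(=O)[C@H]21 | intermediate
13 | 4β,6α-diol | O[C@H]1CC[C@]2(C)CC=C(O[Si](C)(C)C(C)(C)C)C[C@H](O)[C@H]21 | intermediate
14 | 6α-TBS ether with free 4β-OH | O[C@H]1CC[C@]2(C)CC=C(O[Si](C)(C)C(C)(C)C)C[C@H](O[Si](C)(C)C(C)(C)C)[C@H]21 | intermediate
15 | C4 ketone | O=C1CC[C@]2(C)CC=C(O[Si](C)(C)C(C)(C)C)C[C@H](O[Si](C)(C)C(C)(C)C)[C@H]21 | intermediate
16 | 4β-hydroxy-4α-isopropyl bis-silyl compound | CC(C)[C@]1(O)CC[C@]2(C)CC=C(O[Si](C)(C)C(C)(C)C)C[C@H](O[Si](C)(C)C(C)(C)C)[C@H]21 | intermediate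
17 | cesium C8=C9 enolate | [Cs+].CC(C)[C@]1(O)CC[C@]2(C)CC=C([O-])C[C@H](O[Si](C)(C)C(C)(C)C)[C@H]21 | intermediate
18 | C8 alkenyl triflate | CC(C)[C@]1(O)CC[C@]2(C)CC=C(OS(=O)(=O)C(F)(F)F)C[C@H](O[Si](C)(C)C(C)(C)C)[C@H]21 | intermediate
19 | 6-O-TBS-jaeschkeanadiol | CC(C)[C@]1(O)CC[C@]2(C)CC=C(C)C[C@H](O[Si](C)(C)C(C)(C)C)[C@H]21 | intermediate
20 | jaeschkeanadiol (dauc-8-ene-4β,6α-diol) | CC(C)[C@]1(O)CC[C@]2(C)CC=C(C)C[C@H](O)[C@H]21 | intermediate
21 | 4-acetoxybenzoyl chloride | CC(=O)Oc1ccc(cc1)C(=O)Cl | starting material
22 | ferutinin O-acetate | CC(C)[C@]1(O)CC[C@]2(C)CC=C(C)C[C@H](OC(=O)c3ccc(OC(C)=O)cc3)[C@H]21 | intermediate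
23 | ferutinin | CC(C)[C@]1(O)CC[C@]2(C)CC=C(C)C[C@H](OC(=O)c3ccc(O)cc3)[C@H]21 | intermediate
24 | ferutinin 8α,9α-epoxide | CC(C)[C@]1(O)CC[C@]2(C)C[C@@H]3O[C@]3(C)C[C@H](OC(=O)c4ccc(O)cc4)[C@H]21 | intermediate
25 | 8α-hydroxy-9β-phenylselanyl compound | CC(C)[C@]1(O)CC[C@]2(C)C[C@@H]([Se]c3ccccc3)[C@](C)(O)C[C@H](OC(=O)c3ccc(O)cc3)[C@H]21 | intermediate
26 | selenoxide of 25 | CC(C)[C@]1(O)CC[C@]2(C)C[C@@H]([Se](=O)c3ccccc3)[C@](C)(O)C[C@H](OC(=O)c3ccc(O)cc3)[C@H]21 | intermediate
27 | 6α-(4-hydroxybenzoyloxy)dauc-9-ene-4β,8α-diol | CC(C)[C@]1(O)CC[C@]2(C)C=C[C@](C)(O)C[C@H](OC(=O)c3ccc(O)cc3)[C@H]21 | target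

Total step count: 15. Longest linear sequence: 13 steps (1, 2, 5 to 15).

Steps most likely to fail

1. Step 5.
   - What may go wrong: conjugate addition of the dienolate to the unhindered β-carbon of 7, or anionic polymerisation of 7; consumption of 7 by the free C4 alkoxide; protonation of 11 from the convex β face, which would give the cis ring fusion.
   - Fallback: the dianion is given up and a covalent steric shield replaces the lithium alkoxide. The fallback sets out from 4. TESCl and imidazole give the triethylsilyl ether of 4 F1. Its mono-enolate (LDA, 1.1 equiv) is combined with 7 to give the O4-triethylsilyl ketol F2. The bulky silyl ether screens the β face both in the boat array and in the protonation of C5, and no free alkoxide can attack the acylsilane. PPTS in MeOH at 0 °C removes the secondary triethylsilyl ether faster than the TBS enol ether is hydrolysed, and the route is rejoined at 12.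

2. Step 9.
   - What may go wrong: enolisation with loss of the C5 configuration, β-elimination of the C6 silyloxide, or reduction of the hindered ketone by β-hydride transfer from the secondary nucleophile.
   - Fallback: the isopropyl group is built in two stages from a slimmer sp2 nucleophile that has no transferable β-hydride. The fallback sets out from 15. 2-Propenylmagnesium bromide with CeCl3 at −78 °C adds from the α face to give the 4α-isopropenyl carbinol F5. Homogeneous hydrogenation (H2, RhCl(PPh3)3, benzene) then saturates only the 1,1-disubstituted alkene, because the trisubstituted enol silane is inert to this catalyst. The route is rejoined at 16.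

3. Step 7 (together with the acid exposure of the enol silane in step 6).
   - What may go wrong: poor site selectivity between the two secondary hydroxyl groups, silyl migration between O6 and O4, and hydrolysis of the enol silane in acetic acid.
   - Fallback: the two oxygens are differentiated by the reduction itself. The fallback sets out from 12. An Evans–Tishchenko reaction (SmI2, 20 mol%, MeCHO, THF, −10 °C) delivers hydride from the O4-bound hemiacetal to the β face of C6 and leaves the 4β-acetate 6α-alcohol F3. TBSCl and imidazole silylate the only free hydroxyl to give the 4β-acetate 6α-TBS ether F4. K2CO3 in MeOH at 0 °C then removes the acetate, and the route is rejoined at 14.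

Further compounds
F1 | step 5 | (S)-1-[2-methyl-5-(triethylsilyloxy)cyclopent-1-en-1-yl]ethan-1-one | CC(=O)C1=C(C)CC[C@@H]1O[Si](CC)(CC)CC
F2 | step 5 | O4-triethylsilyl ether of ketol 12 | CC[Si](CC)(CC)O[C@H]1CC[C@]2(C)CC=C(O[Si](C)(C)C(C)(C)C)CC(=O)[C@H]21
F3 | step 7 | 4β-acetoxy-6α-ol (C8=C9 TBS enol ether) | CC(=O)O[C@H]1CC[C@]2(C)CC=C(O[Si](C)(C)C(C)(C)C)C[C@H](O)[C@H]21
F4 | step 7 | 4β-acetoxy-6α-TBS ether (C8=C9 TBS enol ether) | CC(=O)O[C@H]1CC[C@]2(C)CC=C(O[Si](C)(C)C(C)(C)C)C[C@H](O[Si](C)(C)C(C)(C)C)[C@H]21
F5 | step 9 | 4β-hydroxy-4α-isopropenyl bis-silyl compound | C=C(C)[C@]1(O)CC[C@]2(C)CC=C(O[Si](C)(C)C(C)(C)C)C[C@H](O[Si](C)(C)C(C)(C)C)[C@H]21
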